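## Retrosynthetic overview

1. Target 11 ⇒ diol 9 by site-selective O-acylation at C8 (C7–OH is neopentylic); 9 ⇒ allylic angelate 8 by osmylation anti to the C9 ester (forms C7–O and C8–O).
2. Key disconnection: the C9–O(angeloyl) bond of 8, made by a ligand-controlled copper-catalysed allylic C–H angeloyloxylation of olefins 5/6 with angelic acid 7.
3. Olefins 5/6 ⇒ alcohol 4 ⇒ ketone 3, by remote C8–H hydroxylation (C8–O) and dehydration.
4. 3 ⇒ enone 2 ⇒ (+)-α-longipinene 1, by allylic C1–H oxidation (C1=O) and face-selective hydrogenation (sets C3).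
5. No ring is built: the cyclobutane and the six- and seven-membered rings (C4, C5, C10, C11) come intact from 1.

Assumption: commercial (+)-α-longipinene (CAS 5989-08-2, from pine turpentine) is the (1R,2S,7R,8R) enantiomer drawn as 1; this is the absolute core configuration the target needs.

Numbering used in all names (longipinane): C1 (C=O), C2, C3 (CH3), C4, C5, C6 (gem-dimethyl), C7, C8, C9, C10 (CH3), C11. The cyclobutane is C4–C5–C11–C10. The six-membered ring is C1–C2–C3–C4–C5–C11. The seven-membered ring is C5–C6–C7–C8–C9–C10–C11.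

## Route

Step 1
Reactants: 1 (+)-α-longipinene (longipin-2-ene)
Product: 2 longipin-2-en-1-one (core stereocentres as in 1)
Conditions: Rh2(cap)4 (cap = caprolactamate, 1 mol%), t-BuOOH (70% aq., 5 equiv), K2CO3, CH2Cl2, 25 °C
Reagents that add atoms: tert-butyl hydroperoxide, CC(C)(C)OO
Why: Radical allylic C–H oxidation (Doyle-type, the α-pinene → verbenone pattern) at C1, the only secondary allylic position, gives the enone without touching a stereocentre or the cyclobutane.

Step 2
Reactants: 2 longipin-2-en-1-one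
Product: 3 (3S)-longipinan-1-one
Conditions: H2 (1 atm), Pd/C (10%), EtOAc, 25 °C
Reagents that add atoms: none
Why: Heterogeneous catalytic hydrogenation delivers hydrogen to the enone face flanked by C5–H, away from the C10 bridge whose methyl covers the other face (as in α-pinene → cis-pinane), which sets C3 with its methyl syn to C10.

Step 3
Reactants: 3 (3S)-longipinan-1-one
Product: 4 (3S)-8-hydroxylongipinan-1-one (both C8 epimers)
Conditions: Mn(OTf)2((S,S)-TIPS-mcp) (2 mol%), H2O2 (50% aq., 1.5 equiv, syringe pump), AcOH (10 equiv), (CF3)2CHOH, 0 °C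
Reagents that add atoms: hydrogen peroxide, OO
Why: Electrophilic manganese-oxo methylene hydroxylation (White–Costas type) picks C8 because the C1 carbonyl deactivates the six-membered ring and C9, and C7 and C9 are neopentylic (the sclareolide C2 pattern); the fluorinated alcohol stops oxidation at the alcohol, and the new C8 centre is erased in step 4.

Step 4
Reactants: 4 (3S)-8-hydroxylongipinan-1-one
Product: 5 (3S)-longipin-7-en-1-one together with 6 (3S)-longipin-8-en-1-one (double-bond isomers, isolated and used as one mixture)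
Conditions: Burgess reagent (MeO2C–N(−)–SO2–N(+)Et3, 1.5 equiv), toluene, 60 °C
Reagents that add atoms: none
Why: Burgess dehydration (syn-elimination of the secondary sulfamate) toward either flanking methylene gives both olefins, and both are carried on because they give the same allyl intermediate in step 5.

Step 5
Reactants: 5 (3S)-longipin-7-en-1-one, 6 (3S)-longipin-8-en-1-one, 7 angelic acid ((Z)-2-methylbut-2-enoic acid)
Product: 8 (3S,9R)-9-angeloyloxylongipin-7-en-1-one (ester oxygen on the ring face toward C11, anti to the C4–C10 bond; same spatial arrangement as 9S in 9 and 11)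
Conditions: [Cu(MeCN)4]PF6 (10 mol%), (S,S)-t-Bu-box (12 mol%), 7 (2 equiv), (t-BuO)2 (1.5 equiv), PhCl/MeCN (4:1), 50 °C
Reagents that add atoms: angelic acid 7, C/C=C(/C)C(=O)O
Why: Proposed new method: a Kharasch–Sosnovsky-type allylic C–H acyloxylation run with the free acid and di-tert-butyl peroxide instead of a perester under a bis(oxazoline)–copper catalyst; monovalent copper cleaves the peroxide, tert-butoxyl abstracts the only allylic hydrogens (C9–H of 5, C7–H of 6) so both isomers converge on one C7–C8–C9 allyl radical lying in the local pseudo-mirror plane of the seven-membered ring, the divalent copper angelate captures it, and C–O reductive elimination from trivalent copper occurs at C9 (C7 is shielded by the C6 gem-dimethyl group) on the face chosen by the ligand (the antipodal ligand is used if the sense is reversed), which sets C9; closest known reactions are the copper–bis(oxazoline) asymmetric Kharasch–Sosnovsky oxidation of cycloalkenes with tert-butyl perbenzoate and copper-catalysed oxidative allylic esterification with carboxylic acids and peroxides.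

Step 6
Reactants: 8 (3S,9R)-9-angeloyloxylongipin-7-en-1-one
Product: 9 (3S,7S,8S,9S)-9-angeloyloxy-7,8-dihydroxylongipinan-1-one
Conditions: OsO4 (2 mol%), NMO (1.5 equiv), acetone/H2O (5:1), 0 °C
Reagents that add atoms: osmium tetroxide (catalytic oxygen carrier), O=[Os](=O)(=O)=O; N-methylmorpholine N-oxide, C[N+]1([O-])CCOCC1; water, O
Why: Upjohn syn-dihydroxylation attacks the isolated cis-olefin faster than the conjugated, trisubstituted angelate and on the face anti to the allylic C9 acyloxy group (Kishi's rule; the rest of the ring environment is nearly symmetric), which sets C7–O and C8–O cis to each other and trans to C9–O.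

Step 7
Reactants: 9 (3S,7S,8S,9S)-9-angeloyloxy-7,8-dihydroxylongipinan-1-one, 10 isovaleric anhydride
Product: 11 (3S,4S,5S,7S,8S,9S,10R,11R)-9-angeloyloxy-7-hydroxy-8-isovaleroyloxylongipinan-1-one (target)
Conditions: 10 (1.1 equiv), DMAP (0.1 equiv), pyridine, CH2Cl2, −20 to 0 °C
Reagents that add atoms: isovaleric anhydride 10, CC(C)CC(=O)OC(=O)CC(C)C
Why: DMAP-catalysed (Steglich-type) acylation esterifies C8–OH and leaves the neopentylic C7–OH next to the gem-dimethyl carbon free; no stereocentre changes.

## Compound list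

1 | (+)-α-longipinene, (1R,2S,7R,8R)-2,6,6,9-tetramethyltricyclo[5.4.0.0(2,8)]undec-9-ene | C1CCC(C)(C)[C@H]2[C@@H]3C(C)=CC[C@H]2[C@@]31C | starting material
2 | longipin-2-en-1-one | C1CCC(C)(C)[C@H]2[C@@H]3C(C)=CC(=O)[C@H]2[C@@]31C | intermediate
3 | (3S)-longipinan-1-one | C1CCC(C)(C)[C@H]2[C@@H]3[C@@H](C)CC(=O)[C@H]2[C@@]31C | intermediate
4 | (3S)-8-hydroxylongipinan-1-one (C8 unspecified, both epimers) | C1C(O)CC(C)(C)[C@H]2[C@@H]3[C@@H](C)CC(=O)[C@H]2[C@@]31C | intermediate
5 | (3S)-longipin-7-en-1-one (C7=C8) | C1C=CC(C)(C)[C@H]2[C@@H]3[C@@H](C)CC(=O)[C@H]2[C@@]31C | intermediate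
6 | (3S)-longipin-8-en-1-one (C8=C9) | C1=CCC(C)(C)[C@H]2[C@@H]3[C@@H](C)CC(=O)[C@H]2[C@@]31C | intermediate
7 | angelic acid, (Z)-2-methylbut-2-enoic acid | C/C=C(/C)C(=O)O | starting material
8 | (3S,9R)-9-angeloyloxylongipin-7-en-1-one | C/C=C(/C)C(=O)O[C@@H]1C=CC(C)(C)[C@H]2[C@@H]3[C@@H](C)CC(=O)[C@H]2[C@@]31C | intermediate
9 | (3S,7S,8S,9S)-9-angeloyloxy-7,8-dihydroxylongipinan-1-one | C/C=C(/C)C(=O)O[C@@H]1[C@@H](O)[C@@H](O)C(C)(C)[C@H]2[C@@H]3[C@@H](C)CC(=O)[C@H]2[C@@]31C | intermediate
10 | isovaleric anhydride (3-methylbutanoic anhydride) | CC(C)CC(=O)OC(=O)CC(C)C | starting material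
11 | (3S,4S,5S,7S,8S,9S,10R,11R)-9-angeloyloxy-7-hydroxy-8-isovaleroyloxylongipinan-1-one | C/C=C(/C)C(=O)O[C@@H]1[C@@H](OC(=O)CC(C)C)[C@@H](O)C(C)(C)[C@H]2[C@@H]3[C@@H](C)CC(=O)[C@H]2[C@@]31C | target

## Step count and risk

Total: 7 steps. Longest linear sequence: 7 steps (1 → 11).

Step 5 (proposed new step). Risks are C7 versus C9 regiochemistry, facial control in a nearly symmetric ring environment, and Z→E scrambling of the angelate under radical conditions. The fallback uses known chemistry, sets out from the mixture of 5 and 6 and comes back at 8. The established Kharasch–Sosnovsky benzoyloxylation (tert-butyl perbenzoate, [Cu(MeCN)4]PF6, (S,S)-t-Bu-box, MeCN/acetone) gives (3S,9R)-9-benzoyloxylongipin-7-en-1-one F2. Methanolysis (K2CO3, MeOH) gives (3S,9R)-9-hydroxylongipin-7-en-1-one F3. Any C9 epimer is a separable diastereomer and is converged by Mitsunobu inversion with angelic acid (PPh3, DIAD). Yamaguchi esterification of F3 (angelic acid, 2,4,6-trichlorobenzoyl chloride, Et3N, then DMAP, toluene) gives 8 without angelate isomerisation.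

Step 3. Risks are site selectivity (C8 versus C7, C9 or C3–H) and over-oxidation. The fallback sets out from 3 and comes back at 4. The substrate is oxidised deliberately to the ketone with a stoichiometric dioxirane (methyl(trifluoromethyl)dioxirane, CH2Cl2, −20 °C), giving (3S)-longipinane-1,8-dione F1. The unhindered C8 carbonyl is then reduced chemoselectively (NaBH4, MeOH, −40 °C) to 4; the C1 carbonyl is shielded by the cyclobutane bridgehead and the C10 methyl.

Step 6. Risks are competing osmylation of the angelate double bond and low facial selectivity. The fallback sets out from the mixture of 5 and 6 and comes back at 9, making the diol before the angelate exists. Benzoate F2 (made as above) is dihydroxylated (OsO4, NMO) to (3S,7S,8S,9S)-9-benzoyloxy-7,8-dihydroxylongipinan-1-one F4. This is protected (2,2-dimethoxypropane, PPTS) as the 9-benzoate 7,8-acetonide F5. Debenzoylation (K2CO3, MeOH) gives the 9-hydroxy 7,8-acetonide F6. Yamaguchi esterification with angelic acid gives the 9-angelate 7,8-acetonide F7. Deprotection (80% AcOH, 40 °C) gives 9.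

## Further compounds

F1 | step 3 | (3S)-longipinane-1,8-dione | C1C(=O)CC(C)(C)[C@H]2[C@@H]3[C@@H](C)CC(=O)[C@H]2[C@@]31C
F2 | step 5 | (3S,9R)-9-benzoyloxylongipin-7-en-1-one | O=C(c1ccccc1)O[C@@H]1C=CC(C)(C)[C@H]2[C@@H]3[C@@H](C)CC(=O)[C@H]2[C@@]31C
F3 | step 5 | (3S,9R)-9-hydroxylongipin-7-en-1-one | O[C@@H]1C=CC(C)(C)[C@H]2[C@@H]3[C@@H](C)CC(=O)[C@H]2[C@@]31C
F4 | step 6 | (3S,7S,8S,9S)-9-benzoyloxy-7,8-dihydroxylongipinan-1-one | O=C(c1ccccc1)O[C@@H]1[C@@H](O)[C@@H](O)C(C)(C)[C@H]2[C@@H]3[C@@H](C)CC(=O)[C@H]2[C@@]31C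
F5 | step 6 | 9-benzoyloxy-7,8-O-isopropylidene-7,8-dihydroxylongipinan-1-one (configuration as F4) | O=C(c1ccccc1)O[C@@H]1[C@@H](OC4(C)C)[C@@H](O4)C(C)(C)[C@H]2[C@@H]3[C@@H](C)CC(=O)[C@H]2[C@@]31C
F6 | step 6 | 9-hydroxy-7,8-O-isopropylidene-7,8-dihydroxylongipinan-1-one (configuration as F4) | O[C@@H]1[C@@H](OC4(C)C)[C@@H](O4)C(C)(C)[C@H]2[C@@H]3[C@@H](C)CC(=O)[C@H]2[C@@]31C
F7 | step 6 | 9-angeloyloxy-7,8-O-isopropylidene-7,8-dihydroxylongipinan-1-one (configuration as 9) | C/C=C(/C)C(=O)O[C@@H]1[C@@H](OC4(C)C)[C@@H](O4)C(C)(C)[C@H]2[C@@H]3[C@@H](C)CC(=O)[C@H]2[C@@]31C
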